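The numbers in the tables were generated by integration on assumed constants, noise included.

| flask | E | remark | time |
|---|---|---|---|
| ochre | 0.090 M | run made earlier |  |
| blue | 0.14 M | run made earlier |  |
| flask | 0.18 M |  | 20 h |

| run | time / h | L / % | Q / % |
|---|---|---|---|
| ochre | 1.00 | 25.0 | 13.8 |
| ochre | 1.33 | 25.0 | 17.7 |
| ochre | 2.00 | 19.2 | 23.2 |
| ochre | 3.00 | 10.1 | 24.8 |
| ochre | 5.00 | 4.0 | 25.6 |
| ochre | 8.00 | 1.9 | 24.6 |
| ochre | 12.0 | 2.9 | 23.6 |
| blue | 0.667 | 19.6 | 9.5 |
| blue | 2.00 | 18.4 | 21.8 |
| blue | 3.00 | 10.6 | 24.4 |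
| blue | 5.00 | 5.0 | 25.6 |
| blue | 8.00 | 2.9 | 23.8 |
| blue | 10.0 | 2.1 | 24.4 |
| blue | 12.0 | 2.3 | 22.6 |

(readings scatter by 0.5 percentage points)

- what was read earlier has a scatter of 0.5 percentage points, one standard deviation

1. ratio of L to Q at 8.0 min
2. ratio of L to Q at 20 h

In a one-step world L and Q leave E in a fixed proportion, so their lead Λ = ln(L/Q), the logarithm of the selectivity, stays flat, and zero on this scale means equal amounts. We therefore follow the rate at which Λ moves. The ochre and blue percentages lie close, with L at 19.2% and 18.4% after 2.00 h, so we carry them unchanged to the flask.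

Between 0.667 h and 2.00 h the blue run's Λ falls at 0.671 h⁻¹. If we assume that fall held steadily back to 8.0 min, the ratio there is 2.95.

From 8.00 h on, the L readings of both runs lie near a floor, and between 5.00 h and 12.0 h the pooled Q readings of the two runs shrink at 0.0147 h⁻¹. This rate is the late climb c, the hourly rise of Λ while L stays flat. The fall reads faster than c by a factor of 45.6, but c accumulates: from the pooled ratio of 0.113 read at 12.0 h, we reckon 0.127 for the flask at 20 h.

The forecast, lower than ours on both, gives 2.5 and 0.11, judging that “L appears to have levelled off”.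

The flask gives 2.85 at 8.0 min and 0.134 at 20 h. Starting from its own state at 10.0 h, with L 2.76% and Q 23.7%, c carries the ratio to 0.135 at 20 h.

    L ⇌ X (K = 22.0, k = 0.0160 min⁻¹)
    G → Z (k = 0.00340 min⁻¹)
    G ⇌ L (K = 2.60, k = 0.0210 min⁻¹)
    G ⇌ Q (K = 11.0, k = 0.00690 min⁻¹)
    E → G (k = 0.0420 min⁻¹)

The neighbouring flask holds 0.11 M of E, with all else held. Since the percentages lay close across charges, we apply the same c from the same pooled readings, which gives 0.127 for this flask too. The neighbouring flask gives 2.85 at 8.0 min and 0.134 at 20 h, the latter 1.06 times our figure. Its L stands at 2.72% and its Q at 20.2% after 20.0 h.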